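**Retrosynthetic overview**

1. The γ-lactone (C8–O7–C6) is made last, by acid-triggered ring expansion of a donor–acceptor cyclopropanecarboxylate (cyclopropane → γ-butyrolactone; the C1–C6 bond is traded for O7–C6), together with MOM removal.
2. The cyclopropane (C1–C5–C6) comes from a 2-aryl-2,5-dihydrofuran-3-carboxylate and a syringyl carbene equivalent (aryldiazomethane made in situ from the aldehyde), added anti to the C2 aryl group.
3. The C2–aryl bond and the C2 stereocentre come from an enantioselective Heck arylation of methyl 4,5-dihydrofuran-3-carboxylate (proposed new step).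
4. Building blocks: catechol → guaiacol → 4-bromoguaiacol MOM ether; p-cresol → 3,5-dibromo-4-hydroxybenzaldehyde → syringaldehyde MOM ether; 2,3-dihydrofuran → β-alkoxyacrylate.
5. Ring order: tetrahydrofuran ring (present from the start) → cyclopropane → γ-lactone.

Assumption: atoms are labelled as in 3,7-dioxabicyclo[3.3.0]octan-8-one (C1, C2–guaiacyl, O3, C4, C5, C6–syringyl, O7, C8=O) in all intermediates; the ligand antipode in step 5 is assigned by analogy with 2,3-dihydrofuran arylations and is swapped if the opposite sense is found.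

**Route**

Step 1
Reactants: 1 catechol (benzene-1,2-diol)
Product: 2 2-methoxyphenol (guaiacol)
Conditions: MeI (1.0 equiv), K2CO3, acetone, reflux (catechol in slight excess)
Reagents that add atoms: iodomethane (CI)
Why: Williamson O-methylation; the first phenoxide forms more easily than the second, so one equivalent of MeI gives mainly the mono-ether.

Step 2
Reactants: 2 2-methoxyphenol
Product: 3 4-bromo-2-methoxyphenol
Conditions: NBS, MeCN, 0 °C
Reagents that add atoms: N-bromosuccinimide (O=C1CCC(=O)N1Br)
Why: Electrophilic aromatic bromination; the free OH is the strongest director and its para position is open.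

Step 3
Reactants: 3 4-bromo-2-methoxyphenol
Product: 4 4-bromo-2-methoxy-1-(methoxymethoxy)benzene
Conditions: NaH, MOMCl, THF, 0 °C → rt
Reagents that add atoms: chloromethyl methyl ether (COCCl)
Why: Phenoxide O-alkylation (MOM ether) masks the phenol for the Pd and base steps and is cleaved by acid in step 10.

Step 4
Reactants: 5 2,3-dihydrofuran
Product: 7 methyl 4,5-dihydrofuran-3-carboxylate, via trichloromethyl ketone 6 (not isolated)
Conditions: Cl3CCOCl, pyridine, CH2Cl2, 0 °C → rt; then MeOH, K2CO3 (cat.), rt
Reagents that add atoms: trichloroacetyl chloride (O=C(Cl)C(Cl)(Cl)Cl); methanol (CO)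
Why: Electrophilic C-acylation of the enol ether at its β-carbon (C1) by addition–elimination, then haloform-type methanolysis of the trichloromethyl ketone gives the β-alkoxyacrylate.

Step 5
Reactants: 4 4-bromo-2-methoxy-1-(methoxymethoxy)benzene; 7 methyl 4,5-dihydrofuran-3-carboxylate
Product: 8 methyl (2R)-2-[3-methoxy-4-(methoxymethoxy)phenyl]-2,5-dihydrofuran-3-carboxylate
Conditions: Pd2(dba)3 (2.5 mol%), (R)-t-Bu-PHOX (6 mol%), Ag2CO3, toluene, 80 °C; 7 (3 equiv)
Reagents that add atoms: none
Why: Proposed new method: oxidative addition of 4 and bromide abstraction by Ag+ give a cationic Ar–Pd(PHOX)+ that binds the push–pull C2=C1 bond of 7; the aryl group migrates to C2 (α to the ring oxygen and β to the ester, so enol-ether and acrylate polarisation agree) on the face chosen by the ligand, which sets C2; the C1–Pd ester enolate has its only syn β-hydrogen on C5 (the C2–H is anti), so β-hydride elimination gives the conjugated C1=C5 alkene, and PHOX-type ligands release the alkene before Pd–H re-addition; closest known reactions are the Hayashi/Pfaltz enantioselective Heck arylation of 2,3-dihydrofuran and the Heck arylation of acyclic β-alkoxyacrylates, not yet shown on a cyclic β-alkoxyacrylate.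

Step 6
Reactants: 9 4-methylphenol (p-cresol)
Product: 12 3,5-dibromo-4-hydroxybenzaldehyde, via 2,6-dibromo-4-methylphenol 10 (not isolated), via 2,6-dibromo-4-(dibromomethyl)phenol 11 (not isolated)
Conditions: Br2 (2 equiv), o-dichlorobenzene, 35 °C; Br2 (2 equiv), 150 °C; H2O, 100 °C
Reagents that add atoms: bromine (BrBr); water (O)
Why: Ring bromination ortho to OH (SEAr), then thermal benzylic dibromination of the para-methyl group and hydrolysis of the benzal bromide to the aldehyde (known one-pot p-cresol process).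

Step 7
Reactants: 12 3,5-dibromo-4-hydroxybenzaldehyde
Product: 13 4-hydroxy-3,5-dimethoxybenzaldehyde (syringaldehyde)
Conditions: NaOMe, CuCl (cat.), DMF–MeOH, 115 °C
Reagents that add atoms: sodium methoxide ([Na+].[O-]C)
Why: Copper(I)-catalysed Ullmann-type methoxylation replaces both aryl bromides, helped by the para-formyl group (known syringaldehyde synthesis).

Step 8
Reactants: 13 4-hydroxy-3,5-dimethoxybenzaldehyde
Product: 14 3,5-dimethoxy-4-(methoxymethoxy)benzaldehyde
Conditions: NaH, MOMCl, DMF, 0 °C → rt
Reagents that add atoms: chloromethyl methyl ether (COCCl)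
Why: Phenoxide O-alkylation (MOM ether) protects the phenol during the basic diazo step.

Step 9
Reactants: 8 methyl (2R)-2-[3-methoxy-4-(methoxymethoxy)phenyl]-2,5-dihydrofuran-3-carboxylate; 14 3,5-dimethoxy-4-(methoxymethoxy)benzaldehyde
Product: 18 methyl (1R,2R,5R,6S)-6-[3,5-dimethoxy-4-(methoxymethoxy)phenyl]-2-[3-methoxy-4-(methoxymethoxy)phenyl]-3-oxabicyclo[3.1.0]hexane-1-carboxylate, via tosylhydrazone 15 (not isolated), via aryldiazomethane 16 (not isolated), via 1-pyrazoline 17 (not isolated)
Conditions: 14 (2.5 equiv), TsNHNH2, 1,4-dioxane, 60 °C; then 8, K2CO3, 100 °C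
Reagents that add atoms: none
Why: 1,3-Dipolar cycloaddition of the aryldiazomethane formed in situ (Bamford–Stevens) to the enoate C1=C5 (carbon to C5, nitrogen to C1) on the face anti to the C2 aryl group, then thermal N2 loss from the 1-pyrazoline closes C1–C6; this sets C1 and C5, the C6 aryl lies mainly exo and its configuration is reset in step 10.

Step 10
Reactants: 18 methyl (1R,2R,5R,6S)-6-[3,5-dimethoxy-4-(methoxymethoxy)phenyl]-2-[3-methoxy-4-(methoxymethoxy)phenyl]-3-oxabicyclo[3.1.0]hexane-1-carboxylate
Product: 20 (1S,2S,5R,6S)-6-(4-hydroxy-3,5-dimethoxyphenyl)-2-(4-hydroxy-3-methoxyphenyl)-3,7-dioxabicyclo[3.3.0]octan-8-one, via bis-phenol cyclopropane ester 19 (not isolated)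
Conditions: TFA–H2O (9:1), 0 °C → rt
Reagents that add atoms: water (O)
Why: Aqueous TFA cleaves both MOM acetals, and the freed 4-hydroxy-3,5-dimethoxyphenyl donor with the protonated ester acceptor ionises the C1–C6 bond to a quinone-methide-like C6 cation and the ester enol; the enol oxygen closes onto C6, C1 is protonated from the convex face (cis fusion is the only unstrained outcome), water expels methanol from the O-methyl lactonium, and the syringyl group takes the exo position (trans to C4) in the reversible benzylic C–O closure; this is an acid-mediated ring-opening lactonisation of a donor–acceptor cyclopropanecarboxylate (Cloke–Wilson-type ring expansion), with C2 and C5 untouched.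

**Compound list**

1 | benzene-1,2-diol (catechol) | Oc1ccccc1O | starting material
2 | 2-methoxyphenol (guaiacol) | COc1ccccc1O | intermediate
3 | 4-bromo-2-methoxyphenol | COc1cc(Br)ccc1O | intermediate
4 | 4-bromo-2-methoxy-1-(methoxymethoxy)benzene | COCOc1ccc(Br)cc1OC | intermediate
5 | 2,3-dihydrofuran | C1CC=CO1 | starting material
6 | 2,2,2-trichloro-1-(4,5-dihydrofuran-3-yl)ethan-1-one | O=C(C1=COCC1)C(Cl)(Cl)Cl | intermediate (not isolated)
7 | methyl 4,5-dihydrofuran-3-carboxylate | COC(=O)C1=COCC1 | intermediate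
8 | methyl (2R)-2-[3-methoxy-4-(methoxymethoxy)phenyl]-2,5-dihydrofuran-3-carboxylate | COc1cc([C@H]2OCC=C2C(=O)OC)ccc1OCOC | intermediate
9 | 4-methylphenol (p-cresol) | Cc1ccc(O)cc1 | starting material
10 | 2,6-dibromo-4-methylphenol | Cc1cc(Br)c(O)c(Br)c1 | intermediate (not isolated)
11 | 2,6-dibromo-4-(dibromomethyl)phenol | BrC(Br)c1cc(Br)c(O)c(Br)c1 | intermediate (not isolated)
12 | 3,5-dibromo-4-hydroxybenzaldehyde | O=Cc1cc(Br)c(O)c(Br)c1 | intermediate
13 | 4-hydroxy-3,5-dimethoxybenzaldehyde (syringaldehyde) | COc1cc(C=O)cc(OC)c1O | intermediate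
14 | 3,5-dimethoxy-4-(methoxymethoxy)benzaldehyde | COCOc1c(OC)cc(C=O)cc1OC | intermediate
15 | N'-[(E)-[3,5-dimethoxy-4-(methoxymethoxy)phenyl]methylidene]-4-methylbenzenesulfonohydrazide | COCOc1c(OC)cc(/C=N/NS(=O)(=O)c2ccc(C)cc2)cc1OC | intermediate (not isolated)
16 | 5-(diazomethyl)-1,3-dimethoxy-2-(methoxymethoxy)benzene | COCOc1c(OC)cc(C=[N+]=[N-])cc1OC | intermediate (not isolated)
17 | methyl (3aR,6R,6aS)-3-[3,5-dimethoxy-4-(methoxymethoxy)phenyl]-6-[3-methoxy-4-(methoxymethoxy)phenyl]-3,3a,4,6-tetrahydro-6aH-furo[3,4-c]pyrazole-6a-carboxylate (C3 epimers) | COc1cc([C@H]2OC[C@@H]3C(c4cc(OC)c(OCOC)c(OC)c4)N=N[C@]23C(=O)OC)ccc1OCOC | intermediate (not isolated)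
18 | methyl (1R,2R,5R,6S)-6-[3,5-dimethoxy-4-(methoxymethoxy)phenyl]-2-[3-methoxy-4-(methoxymethoxy)phenyl]-3-oxabicyclo[3.1.0]hexane-1-carboxylate | COc1cc([C@H]2OC[C@@H]3[C@@H](c4cc(OC)c(OCOC)c(OC)c4)[C@]23C(=O)OC)ccc1OCOC | intermediate
19 | methyl (1R,2R,5R,6S)-6-(4-hydroxy-3,5-dimethoxyphenyl)-2-(4-hydroxy-3-methoxyphenyl)-3-oxabicyclo[3.1.0]hexane-1-carboxylate | COc1cc([C@H]2OC[C@@H]3[C@@H](c4cc(OC)c(O)c(OC)c4)[C@]23C(=O)OC)ccc1O | intermediate (not isolated)
20 | (1S,2S,5R,6S)-6-(4-hydroxy-3,5-dimethoxyphenyl)-2-(4-hydroxy-3-methoxyphenyl)-3,7-dioxabicyclo[3.3.0]octan-8-one (CNP0142585.1) | COc1cc([C@H]2OC[C@H]3[C@@H]2C(=O)O[C@@H]3c2cc(OC)c(O)c(OC)c2)ccc1O | target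

**Step count and risks**

Total step count: 10. Longest linear sequence: 6 (steps 1, 2, 3, 5, 9, 10).

Most likely to fail, first: step 5, the proposed Heck arylation. The trisubstituted push–pull alkene may insert slowly. The Pd ester enolate may switch faces and eliminate towards C2, giving the achiral 2-aryl-4,5-dihydrofuran. The ee may be low. The fallback uses known chemistry, sets out from 4 and returns at 8. Bromine–lithium exchange on 4 (n-BuLi, THF, −78 °C) and a DMF quench give 3-methoxy-4-(methoxymethoxy)benzaldehyde F1. A catalytic enantioselective Morita–Baylis–Hillman reaction with methyl acrylate (chiral bifunctional phosphine–thiourea or β-isocupreidine-type catalyst, antipode chosen for R; ee upgraded by crystallisation if needed) gives methyl (R)-2-{hydroxy[3-methoxy-4-(methoxymethoxy)phenyl]methyl}prop-2-enoate F2. O-Allylation (allyl bromide, Ag2O, Et2O) gives methyl (R)-2-{[3-methoxy-4-(methoxymethoxy)phenyl](prop-2-en-1-yloxy)methyl}prop-2-enoate F3. Ring-closing metathesis (Grubbs II, CH2Cl2, 40 °C) closes the C1=C5 bond and delivers 8.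

Second: step 9, the cyclopropanation. Cycloaddition to the trisubstituted enoate may be slow against azine or stilbene formation from the diazo compound, and the pyrazoline may tautomerise instead of losing N2.

Third: step 10, the ring expansion with global deprotection. Protic acid may epimerise the C2 benzylic ether once its phenol is free, exo selectivity at C6 may be incomplete, and formaldehyde from the MOM groups may attack the electron-rich rings. The fallback separates the two events, sets out from 18 and returns at 20. With the phenols still protected, a Lewis acid in aprotic medium (Sc(OTf)3 10 mol%, CH2Cl2 with 1–2 equiv H2O, 0 °C) effects the ring-expanding lactonisation to (1S,2S,5R,6S)-6-[3,5-dimethoxy-4-(methoxymethoxy)phenyl]-2-[3-methoxy-4-(methoxymethoxy)phenyl]-3,7-dioxabicyclo[3.3.0]octan-8-one F4. Thiol-assisted MOM cleavage (ZnBr2, n-PrSH, CH2Cl2, 0 °C, minutes), in which the thiol traps the methoxymethyl cation, then gives 20.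

**Further compounds**

F1 | step 5 | 3-methoxy-4-(methoxymethoxy)benzaldehyde | COCOc1ccc(C=O)cc1OC
F2 | step 5 | methyl (R)-2-{hydroxy[3-methoxy-4-(methoxymethoxy)phenyl]methyl}prop-2-enoate | COc1cc([C@@H](O)C(=C)C(=O)OC)ccc1OCOC
F3 | step 5 | methyl (R)-2-{[3-methoxy-4-(methoxymethoxy)phenyl](prop-2-en-1-yloxy)methyl}prop-2-enoate | COc1cc([C@@H](OCC=C)C(=C)C(=O)OC)ccc1OCOC
F4 | step 10 | (1S,2S,5R,6S)-6-[3,5-dimethoxy-4-(methoxymethoxy)phenyl]-2-[3-methoxy-4-(methoxymethoxy)phenyl]-3,7-dioxabicyclo[3.3.0]octan-8-one | COc1cc([C@H]2OC[C@H]3[C@@H]2C(=O)O[C@@H]3c2cc(OC)c(OCOC)c(OC)c2)ccc1OCOC
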